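Start with the easy entry: keep the ledger on the substrate, the limiting reagent of the flask, whose 19 mM stands below the 24.7 mM of partner.

| flask | substrate | partner | remark | time |
|---|---|---|---|---|
| amber | 27 mM | 24.7 mM | run made earlier |  |
| green | 42 mM | 24.7 mM | run made earlier |  |
| violet | 19 mM | 12 mM | run made earlier |  |
| flask | 19 mM | 24.7 mM |  | 20 h |

| run | time / h | target / % | isomer of the product / % |
|---|---|---|---|
| amber | 1.00 | 9 | 0 |
| amber | 3.00 | 19 | 0 |
| amber | 6.00 | 27 | 4 |
| amber | 8.00 | 36 | 4 |
| amber | 12.0 | 41 | 6 |
| amber | 15.0 | 46 | 7 |
| green | 1.00 | 6 | 0 |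
| green | 3.00 | 16 | 0 |
| green | 6.00 | 29 | 3 |
| green | 8.00 | 33 | 6 |
| green | 12.0 | 42 | 3 |
| green | 15.0 | 48 | 9 |
| violet | 1.33 | 10 | 0 |
| violet | 2.50 | 16 | 1 |
| violet | 5.00 | 24 | 2 |
| violet | 8.00 | 37 | 1 |
| violet | 15.0 | 50 | 10 |

(each reading ± 2 percentage points)

- ratio of target to isomer of the product at 20 min
- ratio of target to isomer of the product at 20 h



Book the readings at 15.0 h. Target reads 46%, 48% and 50% on substrate charges of 27 mM, 42 mM and 19 mM, so carry these percentages over to the flask. On average, target holds 48.0% of the charge and isomer 8.67%, and an unread 43.3% closes the books.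

In amber, isomer reads 0% at 3.00 h while target reads 19%, so book isomer as drawn from target at a rate k times target. Take target as growing in step with time and integrate: isomer is then k·t/2 of target. The ratio of target to isomer, multiplied by the time, therefore stays at 2/k; call this the ratio-time product 55.2 h, as pooled from amber and green at 8.00 h. The two isomer readings in that pool sum to 10.0%, each with 2 percentage points of scatter, so treat the product as coarse. Divided by 20 min, it gives 166. Pooling amber, green and violet at 15.0 h gives 83.1 h, which is larger than the earlier product, so do not hold the product fixed that far out; as a rough estimate, divide this later reading by 20 h: 4.15.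

The forecast gives 300 and 4, warning that “the data only show that early isomer is below detection”. My early figure is lower than its figure.

The flask gives 186 and 4.24, and at 20.0 h target is still made 2.19 times faster than it is used up, each step taken net.

    target ⇌ isomer of the product (K = 0.340, k = 5.40 × 10⁻⁴ /min)
    substrate + partner ⇌ intermediate A (K = 690 /M, k = 0.0180 /M/min)
    substrate → target (k = 0.00110 /min)
    substrate + partner ⇌ intermediate B (K = 38.0 /M, k = 0.00300 /M/min)

The ratio-time product of the flask at 20 min is 62.0 h, against the 55.2 h read from the runs. The neighbour flask charged with 62 mM of partner gives 185 at 20 min, a product of 61.7 h.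

The readings are simulated with constants of no real substance; scatter was added.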